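## Retrosynthetic overview

1. The 11-membered carbocycle is opened at the bond between the side-chain CH2 and the quaternary cyclohexene carbon (the ring carbon bearing CH3, between the spiro carbon and the ring CH=). The enabling feature is that this carbon is allylic to the ring CH=C(CH3): the unit C(quaternary)–CH=C(CH3) is a former 3-methylcyclohex-2-enone in which the C(CH3)= carbon was the carbonyl carbon (enol triflate → CH3) and the quaternary carbon the β-carbon. The (Z)-CH=CH next to the CH2 is read as an alkyne, so the nucleophile is an allenylstannane.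
2. The seco compound is assembled from two halves at the acyl–tetronate C3 bond (3-lithio methyl tetronate + decalin aldehyde).
3. Spiro half: Diels–Alder reaction of a 1-methoxy-3-silyloxy diene with (R)-2-tert-butyl-5-methylene-1,3-dioxolan-4-one. The adduct (a β-methoxy silyl enol ether) is the masked enone, and the tetronate ring follows from the Bestmann ylide.
4. Decalin half: intramolecular Diels–Alder reaction of an (E,E,E)-trienal made by anti-aldol and syn-1,3-reduction; the chloropropargyl chain is carried from the first steps.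
5. Order of ring formation: decalin rings A and B together (step 13); cyclohexene (step 19); tetronate (step 21); macrocycle last (step 25).

Key step: step 25

Assumption: in step 6 the chelated magnesium enolate of the (S)-benzyl oxazolidinone is taken to react on the face away from benzyl (as in its alkylations), giving the (2R,3R) anti adduct; with the opposite sense the (R)-auxiliary would be used.

## Route

Step 1
Reactants: 1 methyl (2E,4E)-hexa-2,4-dienoate
Product: 2 methyl (2E,4E)-6-bromohexa-2,4-dienoate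
Conditions: NBS, (PhCO2)2 (cat.), PhCl, 100 °C
Reagents that add atoms: N-bromosuccinimide O=C1CCC(=O)N1Br
Why: Wohl–Ziegler bromination occurs at the only sp3 C–H site, and the pentadienyl-type radical is trapped at the terminus so that the dienoate stays conjugated.

Step 2
Reactants: 2 methyl (2E,4E)-6-bromohexa-2,4-dienoate; 3 prop-2-yn-1-ol
Product: 4 methyl (2E,4E)-9-hydroxynona-2,4-dien-7-ynoate
Conditions: CuI (cat.), NaI, K2CO3, DMF, 20 °C
Reagents that add atoms: none
Why: CuI-mediated coupling of the copper acetylide with the primary dienylic halide (skipped-enyne synthesis) proceeds by SN2 at the terminal carbon and leaves the (E,E)-dienoate untouched.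

Step 3
Reactants: 4 methyl (2E,4E)-9-hydroxynona-2,4-dien-7-ynoate
Product: 5 methyl (2E,4E)-9-chloronona-2,4-dien-7-ynoate
Conditions: PPh3, CCl4, CH2Cl2, 0 → 20 °C
Reagents that add atoms: carbon tetrachloride ClC(Cl)(Cl)Cl
Why: the Appel reaction converts the primary propargylic alcohol into the chloride under neutral conditions that should not isomerise the skipped dienyne.

Step 4
Reactants: 5 methyl (2E,4E)-9-chloronona-2,4-dien-7-ynoate
Product: 6 (2E,4E)-9-chloronona-2,4-dien-7-yn-1-ol
Conditions: i-Bu2AlH (2.2 equiv), CH2Cl2, −78 °C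
Reagents that add atoms: none
Why: 1,2-reduction of the conjugated ester by the aluminium hydride at low temperature, where the propargylic chloride is inert.

Step 5
Reactants: 6 (2E,4E)-9-chloronona-2,4-dien-7-yn-1-ol
Product: 7 (2E,4E)-9-chloronona-2,4-dien-7-ynal
Conditions: MnO2, CH2Cl2, 20 °C
Reagents that add atoms: none
Why: MnO2 oxidises the allylic (dienylic) alcohol selectively to the dienal.

Step 6
Reactants: 7 (2E,4E)-9-chloronona-2,4-dien-7-ynal; 8 (S)-4-benzyl-3-propanoyl-1,3-oxazolidin-2-one
Product: 10 (S)-4-benzyl-3-[(2R,3R,4E,6E)-11-chloro-3-hydroxy-2-methylundeca-4,6-dien-9-ynoyl]-1,3-oxazolidin-2-one, via O-trimethylsilyl ether 9 (not isolated)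
Conditions: MgCl2 (cat.), Et3N, Me3SiCl, EtOAc, 20 °C; then CF3CO2H (cat.), MeOH
Reagents that add atoms: none
Why: the Evans MgCl2-catalysed anti-aldol reaction of the chelated (Z)-enolate with the non-enolisable dienal sets the CH(CH3) and CH(OH) centres anti, the benzyl group shielding one enolate face; methanolysis removes the O-silyl group.

Step 7
Reactants: 10 aldol adduct
Product: 11 (2R,3R,4E,6E)-11-chloro-3-hydroxy-N-methoxy-N,2-dimethylundeca-4,6-dien-9-ynamide
Conditions: MeNH(OMe)·HCl, AlMe3, CH2Cl2, −20 → 0 °C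
Reagents that add atoms: N,O-dimethylhydroxylamine hydrochloride CNOC.Cl
Why: aluminium-amide transamidation (Weinreb), assisted by the free β-hydroxyl, removes the auxiliary without epimerisation or retro-aldol cleavage.

Step 8
Reactants: 11 Weinreb amide
Product: 12 ethyl (4R,5R,6E,8E)-13-chloro-5-hydroxy-4-methyl-3-oxotrideca-6,8-dien-11-ynoate
Conditions: EtOAc, LiN(i-Pr)2 (3.5 equiv), THF, −78 °C; then 11, −78 → −40 °C
Reagents that add atoms: ethyl acetate CCOC(C)=O
Why: Claisen-type acylation of the lithium enolate of ethyl acetate by the Weinreb amide stops at the β-keto ester because the chelated tetrahedral intermediate survives until work-up.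

Step 9
Reactants: 12 β-keto ester
Product: 13 ethyl (3S,4S,5R,6E,8E)-13-chloro-3,5-dihydroxy-4-methyltrideca-6,8-dien-11-ynoate
Conditions: Et2BOMe, NaBH4, THF/MeOH, −78 °C; then MeOH
Reagents that add atoms: none
Why: Narasaka–Prasad reduction of the boron chelate by external hydride gives the 1,3-syn diol, which places the new carbinol anti to the methyl group.

Step 10
Reactants: 13 syn-diol ester
Product: 14 ethyl (3S,4S,5R,6E,8E)-3,5-bis[(tert-butyldimethylsilyl)oxy]-13-chloro-4-methyltrideca-6,8-dien-11-ynoate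
Conditions: t-BuMe2SiOTf, 2,6-lutidine, CH2Cl2, −78 → 0 °C
Reagents that add atoms: tert-butyldimethylsilyl triflate CC(C)(C)[Si](C)(C)OS(=O)(=O)C(F)(F)F
Why: silyl triflate silylates both hindered secondary alcohols, and silyl ethers are chosen because they survive the Lewis acids used later.

Step 11
Reactants: 14 bis-silyl ether ester
Product: 15 (3S,4S,5R,6E,8E)-3,5-bis[(tert-butyldimethylsilyl)oxy]-13-chloro-4-methyltrideca-6,8-dien-11-ynal
Conditions: i-Bu2AlH (1.1 equiv), CH2Cl2, −78 °C
Reagents that add atoms: none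
Why: half-reduction of the β-silyloxy ester stops at the aldehyde because the tetrahedral aluminium hemiacetal is stable at −78 °C.

Step 12
Reactants: 15 aldehyde
Product: 16 (2E,5S,6S,7R,8E,10E)-5,7-bis[(tert-butyldimethylsilyl)oxy]-15-chloro-2,6-dimethylpentadeca-2,8,10-trien-13-ynal
Conditions: Ph3P=C(CH3)CHO, benzene, 70 °C
Reagents that add atoms: 2-(triphenylphosphoranylidene)propanal CC(C=O)=P(c1ccccc1)(c1ccccc1)c1ccccc1
Why: Wittig reaction of the stabilised ylide gives the (E)-2-methyl enal.

Step 13
Reactants: 16 trienal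
Product: 17 trans-decalin aldehyde
Conditions: Me2AlCl, CH2Cl2, −78 → −20 °C
Reagents that add atoms: none
Why: the Lewis-acid-promoted intramolecular Diels–Alder reaction through the formyl-endo, chair-like transition state of the (E,E,E)-trienal gives the trans-fused decalin; the two silyloxy groups sit equatorial on the forming ring (methyl axial), which fixes the face, and the quaternary carbon, both ring-fusion CH and the CH carrying the side chain follow from suprafacial addition.

Step 14
Reactants: 18 (R)-lactic acid; 19 pivalaldehyde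
Product: 20 (2R,5R)-2-tert-butyl-5-methyl-1,3-dioxolan-4-one
Conditions: TsOH (cat.), H2SO4 (cat.), pentane, reflux, Dean–Stark
Reagents that add atoms: none
Why: Seebach acetalisation under water removal gives the cis-dioxolanone (favoured thermodynamically and on crystallisation), storing the lactate chirality in the acetal carbon.

Step 15
Reactants: 20 cis-dioxolanone
Product: 21 5-bromo-2-tert-butyl-5-methyl-1,3-dioxolan-4-one
Conditions: NBS, AIBN (cat.), CCl4, reflux
Reagents that add atoms: N-bromosuccinimide O=C1CCC(=O)N1Br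
Why: radical bromination occurs at the tertiary C–H flanked by oxygen and carbonyl (captodative radical), and the acetal carbon is untouched.

Step 16
Reactants: 21 bromide
Product: 22 (R)-2-tert-butyl-5-methylene-1,3-dioxolan-4-one
Conditions: DBU, Et2O, 0 → 20 °C
Reagents that add atoms: none
Why: E2 dehydrobromination gives the exocyclic alkene, a captodative dienophile whose only stereocentre is the acetal carbon.

Step 17
Reactants: 23 (E)-4-methoxypent-3-en-2-one
Product: 24 (E)-2-methoxyhept-2-en-4-one
Conditions: LiN(i-Pr)2, THF, −78 °C; EtI, DMPU, −78 → −20 °C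
Reagents that add atoms: iodoethane CCI
Why: kinetic deprotonation of the vinylogous ester occurs at the α′-methyl group, and the enolate is alkylated there (Stork–Danheiser-type alkylation).

Step 18
Reactants: 24 (E)-2-methoxyhept-2-en-4-one
Product: 25 (2E,4Z)-2-methoxy-4-[(triisopropylsilyl)oxy]hepta-2,4-diene
Conditions: i-Pr3SiOTf, Et3N, Et2O, 0 → 20 °C
Reagents that add atoms: triisopropylsilyl triflate CC(C)[Si](OS(=O)(=O)C(F)(F)F)(C(C)C)C(C)C
Why: soft enolisation with O-silylation towards the propyl side gives the cross-conjugated (Z)-silyl dienol ether, a Danishefsky-type 1-alkoxy-3-silyloxy diene.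

Step 19
Reactants: 22 (R)-2-tert-butyl-5-methylene-1,3-dioxolan-4-one; 25 (2E,4Z)-2-methoxy-4-[(triisopropylsilyl)oxy]hepta-2,4-diene
Product: 26 spiro-dioxolanone cycloadduct
Conditions: toluene, BHT (cat.), 100 °C, sealed tube
Reagents that add atoms: none
Why: in this Diels–Alder reaction the nucleophilic CH–ethyl terminus of the diene bonds to the CH2 of the dienophile, the diene adds anti to tert-butyl (sets the spiro carbon) and the lactone carbonyl is exo as usual for this dienophile (sets CH–ethyl cis to the ring oxygen); the C(OCH3)(CH3) centre is formed as a mixture and is lost later.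

Step 20
Reactants: 26 cycloadduct
Product: 27 methyl (1S,5R)-5-ethyl-1-hydroxy-2-methoxy-2-methyl-4-[(triisopropylsilyl)oxy]cyclohex-3-ene-1-carboxylate
Conditions: K2CO3 (cat.), MeOH, 0 → 20 °C
Reagents that add atoms: methanol CO
Why: base-catalysed transesterification opens the dioxolanone to the tertiary α-hydroxy methyl ester and pivalaldehyde, leaving the hindered silyl enol ether and the allylic methyl ether intact.

Step 21
Reactants: 27 α-hydroxy ester
Product: 28 spiro methyl tetronate with masked enone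
Conditions: Ph3P=C=C=O, toluene, reflux
Reagents that add atoms: (triphenylphosphoranylidene)ketene O=C=C=P(c1ccccc1)(c1ccccc1)c1ccccc1
Why: addition of the tertiary alcohol to the ketenylidene ylide gives an ester ylide that closes by intramolecular Wittig olefination of the methyl ester (Bestmann ylide tetronate synthesis), giving the 4-methoxy butenolide directly.

Step 22
Reactants: 28 spiro methyl tetronate; 17 trans-decalin aldehyde
Product: 30 coupled carbinol (tetronate C3–CH(OH)–decalin; both carbinol epimers), via 3-lithio tetronate 29 (not isolated)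
Conditions: LiN(i-Pr)2, THF, −78 °C; then 17, −78 °C; aq. NaHCO3
Reagents that add atoms: none
Why: C3-lithiation of the 4-methoxyfuranone and addition to the non-enolisable aldehyde is the standard acyl-tetronate connection, and the masked enone offers no acidic or electrophilic site.

Step 23
Reactants: 30 coupled carbinol
Product: 31 allenylstannane carbinol
Conditions: Bu3SnH, LiN(i-Pr)2, THF, 0 °C; CuBr·SMe2, −78 °C; then 30, −78 °C
Reagents that add atoms: tributyltin hydride (used as Bu3SnLi) CCCC[SnH](CCCC)CCCC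
Why: anti-SN2′ substitution of the propargylic chloride by the stannylcopper reagent gives the 1-substituted 1-stannylallene, and the lithium alkoxide of the carbinol is inert.

Step 24
Reactants: 31 allenylstannane carbinol
Product: 32 seco ketone (3-acyl-4-methoxy tetronate)
Conditions: Dess–Martin periodinane, pyridine, CH2Cl2, 0 °C
Reagents that add atoms: none
Why: buffered Dess–Martin oxidation converts both carbinol epimers into one ketone and removes the ionisable allylic C–O bond before the Lewis-acid step.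

Step 25
Reactants: 32 seco ketone
Product: 34 macrocyclic cycloundecyne silyl enol ether, via silyloxyallyl cation 33 (not isolated)
Conditions: Me3SiOTf (1.5 equiv), 2,6-di-tert-butyl-4-methylpyridine, CH2Cl2 (1 mM), −78 → −40 °C
Reagents that add atoms: none
Why: Proposed new method: Me3SiOTf ionises the tertiary allylic methyl ether (pushed by the silyl enol ether) to cation 33, whose γ-carbon (the ring carbon bearing CH3 next to the spiro carbon) is attacked by the CH2 terminus of the tethered allenylstannane in an SE2′ process that expels Bu3Sn+ and leaves the alkyne and a regiodefined silyl enol ether; the closest known reactions are the intermolecular Lewis-acid-promoted conjugate propargylation of enones with allenylstannanes and intramolecular Hosomi–Sakurai cyclisations onto β,β-disubstituted enones, neither of which has been used to close a macrocycle. The 11-membered carbocycle closes in an 11-exo-trig sense at the cationic carbon, the allenyl unit becoming the endocyclic alkyne. The new quaternary stereocentre is set by attack anti to the pseudoaxial bond from the spiro carbon to tetronate C4 (the smaller ring oxygen takes the pseudoequatorial site to avoid A(1,2) strain with the vinylic CH3), which puts the new CH2 cis to the ring oxygen and trans to tetronate C4 as in the target. The selectivities needed are γ- over carbonyl-carbon attack (secured by the soft π-nucleophile), propargyl over allenyl product (secured by the SE2′ course of 1-stannylallenes) and ring closure over oligomerisation (secured by high dilution). Loss of a proton to the free enone is not destructive because the enone re-enters through O-silylation.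

Step 26
Reactants: 34 macrocyclic silyl enol ether
Product: 35 macrocyclic enol triflate
Conditions: CsF, PhNTf2, DME, 20 °C
Reagents that add atoms: N-phenylbis(trifluoromethanesulfonimide) O=S(=O)(N(c1ccccc1)S(=O)(=O)C(F)(F)F)C(F)(F)F
Why: fluoride releases the regiodefined enolate and PhNTf2 traps it on oxygen, so the triflate sits on the carbon that must carry the methyl group; the enolate has no β-leaving group.

Step 27
Reactants: 35 macrocyclic enol triflate
Product: 36 macrocyclic cycloalkyne with the complete cyclohexene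
Conditions: Me2Zn, Pd(PPh3)4 (cat.), THF, 0 → 20 °C
Reagents that add atoms: dimethylzinc C[Zn]C
Why: Negishi cross-coupling (oxidative addition of the enol triflate to zerovalent palladium, transmetalation from zinc, reductive elimination) puts the methyl group on the ring alkene.

Step 28
Reactants: 36 macrocyclic cycloalkyne
Product: 37 (Z)-macrocycle (bis-silyl ether, methyl tetronate)
Conditions: H2 (1 atm), Pd/CaCO3 poisoned with Pb(OAc)2, quinoline, EtOAc, 20 °C
Reagents that add atoms: none
Why: Lindlar syn-semihydrogenation of the ring alkyne gives the (Z)-alkene, and the di- and trisubstituted alkenes should not be reduced over the poisoned catalyst.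

Step 29
Reactants: 37 (Z)-macrocycle
Product: 38 bis-silyl ether of the target
Conditions: LiCl, DMSO, 50 °C; dilute HCl work-up
Reagents that add atoms: none
Why: SN2 demethylation of the vinylogous methyl ester by chloride liberates the 3-acyl tetronic acid.

Step 30
Reactants: 38 bis-silyl ether of the target
Product: 39 CNP0259772.1
Conditions: HF·pyridine, pyridine, THF, 0 → 20 °C
Reagents that add atoms: none
Why: fluoride cleaves both silyl ethers without touching any stereocentre.

## Compound list

1 | methyl (2E,4E)-hexa-2,4-dienoate (methyl sorbate) | COC(=O)/C=C/C=C/C | starting material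
2 | methyl (2E,4E)-6-bromohexa-2,4-dienoate | COC(=O)/C=C/C=C/CBr | intermediate
3 | prop-2-yn-1-ol | C#CCO | starting material
4 | methyl (2E,4E)-9-hydroxynona-2,4-dien-7-ynoate | COC(=O)/C=C/C=C/CC#CCO | intermediate
5 | methyl (2E,4E)-9-chloronona-2,4-dien-7-ynoate | COC(=O)/C=C/C=C/CC#CCCl | intermediate
6 | (2E,4E)-9-chloronona-2,4-dien-7-yn-1-ol | OC/C=C/C=C/CC#CCCl | intermediate
7 | (2E,4E)-9-chloronona-2,4-dien-7-ynal | O=C/C=C/C=C/CC#CCCl | intermediate
8 | (S)-4-benzyl-3-propanoyl-1,3-oxazolidin-2-one | CCC(=O)N1[C@@H](Cc2ccccc2)COC1=O | starting material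
9 | O-trimethylsilyl ether of 10 | O=C1OC[C@H](Cc2ccccc2)N1C(=O)[C@H](C)[C@H](O[Si](C)(C)C)/C=C/C=C/CC#CCCl | intermediate
10 | (S)-4-benzyl-3-[(2R,3R,4E,6E)-11-chloro-3-hydroxy-2-methylundeca-4,6-dien-9-ynoyl]-1,3-oxazolidin-2-one | O=C1OC[C@H](Cc2ccccc2)N1C(=O)[C@H](C)[C@H](O)/C=C/C=C/CC#CCCl | intermediate
11 | (2R,3R,4E,6E)-11-chloro-3-hydroxy-N-methoxy-N,2-dimethylundeca-4,6-dien-9-ynamide | CON(C)C(=O)[C@H](C)[C@H](O)/C=C/C=C/CC#CCCl | intermediate
12 | ethyl (4R,5R,6E,8E)-13-chloro-5-hydroxy-4-methyl-3-oxotrideca-6,8-dien-11-ynoate | CCOC(=O)CC(=O)[C@H](C)[C@H](O)/C=C/C=C/CC#CCCl | intermediate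
13 | ethyl (3S,4S,5R,6E,8E)-13-chloro-3,5-dihydroxy-4-methyltrideca-6,8-dien-11-ynoate | CCOC(=O)C[C@H](O)[C@H](C)[C@H](O)/C=C/C=C/CC#CCCl | intermediate
14 | ethyl (3S,4S,5R,6E,8E)-3,5-bis[(tert-butyldimethylsilyl)oxy]-13-chloro-4-methyltrideca-6,8-dien-11-ynoate | CCOC(=O)C[C@H](O[Si](C)(C)C(C)(C)C)[C@H](C)[C@H](O[Si](C)(C)C(C)(C)C)/C=C/C=C/CC#CCCl | intermediate
15 | (3S,4S,5R,6E,8E)-3,5-bis[(tert-butyldimethylsilyl)oxy]-13-chloro-4-methyltrideca-6,8-dien-11-ynal | O=CC[C@H](O[Si](C)(C)C(C)(C)C)[C@H](C)[C@H](O[Si](C)(C)C(C)(C)C)/C=C/C=C/CC#CCCl | intermediate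
16 | (2E,5S,6S,7R,8E,10E)-5,7-bis[(tert-butyldimethylsilyl)oxy]-15-chloro-2,6-dimethylpentadeca-2,8,10-trien-13-ynal | O=C/C(C)=C/C[C@H](O[Si](C)(C)C(C)(C)C)[C@H](C)[C@H](O[Si](C)(C)C(C)(C)C)/C=C/C=C/CC#CCCl | intermediate
17 | 2-(4-chlorobut-2-yn-1-yl)-5,7-bis[(tert-butyldimethylsilyl)oxy]-1,6-dimethyl-1,2,4a,5,6,7,8,8a-octahydronaphthalene-1-carbaldehyde; trans ring fusion, CHO cis to H-8a and to the C2 chain, 5-OSi/6-CH3/7-OSi all cis to H-4a, absolute configuration as in 39 | O=C[C@@]1(C)[C@@H]2C[C@H](O[Si](C)(C)C(C)(C)C)[C@H](C)[C@H](O[Si](C)(C)C(C)(C)C)[C@H]2C=C[C@H]1CC#CCCl | intermediate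
18 | (R)-lactic acid | C[C@@H](O)C(=O)O | starting material
19 | pivalaldehyde (2,2-dimethylpropanal) | CC(C)(C)C=O | starting material
20 | (2R,5R)-2-tert-butyl-5-methyl-1,3-dioxolan-4-one (cis) | C[C@H]1O[C@@H](C(C)(C)C)OC1=O | intermediate
21 | 5-bromo-2-tert-butyl-5-methyl-1,3-dioxolan-4-one (acetal carbon as in 20, C5 epimers) | CC1(Br)O[C@@H](C(C)(C)C)OC1=O | intermediate
22 | (R)-2-tert-butyl-5-methylene-1,3-dioxolan-4-one | C=C1O[C@@H](C(C)(C)C)OC1=O | intermediate
23 | (E)-4-methoxypent-3-en-2-one | CC(=O)/C=C(\C)OC | starting material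
24 | (E)-2-methoxyhept-2-en-4-one | CCCC(=O)/C=C(\C)OC | intermediate
25 | (2E,4Z)-2-methoxy-4-[(triisopropylsilyl)oxy]hepta-2,4-diene | CC/C=C(\O[Si](C(C)C)(C(C)C)C(C)C)/C=C(\C)OC | intermediate
26 | (2R)-2-tert-butyl-5'-ethyl-2'-methoxy-2'-methyl-4'-[(triisopropylsilyl)oxy]spiro[1,3-dioxolane-4,1'-cyclohex-3'-en]-5-one; spiro carbon and C5' as in 39 (ring O on the spiro carbon cis to ethyl, tert-butyl on the face away from C2'), C2' epimers | CC[C@@H]1C[C@]2(O[C@@H](C(C)(C)C)OC2=O)C(C)(OC)C=C1O[Si](C(C)C)(C(C)C)C(C)C | intermediate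
27 | methyl (1S,5R)-5-ethyl-1-hydroxy-2-methoxy-2-methyl-4-[(triisopropylsilyl)oxy]cyclohex-3-ene-1-carboxylate (C2 epimers) | CC[C@@H]1C[C@@](O)(C(=O)OC)C(C)(OC)C=C1O[Si](C(C)C)(C(C)C)C(C)C | intermediate
28 | 9-ethyl-4,6-dimethoxy-6-methyl-8-[(triisopropylsilyl)oxy]-1-oxaspiro[4.5]deca-3,7-dien-2-one; spiro C5 and C9 as in 39, C6 epimers | CC[C@@H]1C[C@]2(OC(=O)C=C2OC)C(C)(OC)C=C1O[Si](C(C)C)(C(C)C)C(C)C | intermediate
29 | 3-lithio derivative of 28 | CC[C@@H]1C[C@]2(OC(=O)C([Li])=C2OC)C(C)(OC)C=C1O[Si](C(C)C)(C(C)C)C(C)C | intermediate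
30 | carbinol from 28 (tetronate C3) and 17 (CHO carbon); carbinol and C(OCH3) epimers, all other centres as in 17 and 28 | CC[C@@H]1C[C@]2(OC(=O)C(C(O)[C@@]3(C)[C@@H]4C[C@H](O[Si](C)(C)C(C)(C)C)[C@H](C)[C@H](O[Si](C)(C)C(C)(C)C)[C@H]4C=C[C@H]3CC#CCCl)=C2OC)C(C)(OC)C=C1O[Si](C(C)C)(C(C)C)C(C)C | intermediate
31 | as 30, with the chain CH2–C(SnBu3)=C=CH2 in place of CH2–C≡C–CH2Cl | CC[C@@H]1C[C@]2(OC(=O)C(C(O)[C@@]3(C)[C@@H]4C[C@H](O[Si](C)(C)C(C)(C)C)[C@H](C)[C@H](O[Si](C)(C)C(C)(C)C)[C@H]4C=C[C@H]3CC(=C=C)[Sn](CCCC)(CCCC)CCCC)=C2OC)C(C)(OC)C=C1O[Si](C(C)C)(C(C)C)C(C)C | intermediate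
32 | ketone from 31 (3-acyl-4-methoxy tetronate; C(OCH3) epimers) | CC[C@@H]1C[C@]2(OC(=O)C(C(=O)[C@@]3(C)[C@@H]4C[C@H](O[Si](C)(C)C(C)(C)C)[C@H](C)[C@H](O[Si](C)(C)C(C)(C)C)[C@H]4C=C[C@H]3CC(=C=C)[Sn](CCCC)(CCCC)CCCC)=C2OC)C(C)(OC)C=C1O[Si](C(C)C)(C(C)C)C(C)C | intermediate
33 | silyloxyallyl cation (O-silylated enone) from 32, triflate salt | CC[C@@H]1C[C@]2(OC(=O)C(C(=O)[C@@]3(C)[C@@H]4C[C@H](O[Si](C)(C)C(C)(C)C)[C@H](C)[C@H](O[Si](C)(C)C(C)(C)C)[C@H]4C=C[C@H]3CC(=C=C)[Sn](CCCC)(CCCC)CCCC)=C2OC)C(C)=CC1=[O+][Si](C(C)C)(C(C)C)C(C)C.[O-]S(=O)(=O)C(F)(F)F | intermediate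
34 | macrocycle: skeleton of 39 with ring alkyne in place of the (Z)-alkene, OSi(i-Pr)3 in place of the ring-alkene CH3, 4-methoxy tetronate with 3-acyl ketone, both OH as silyl ethers; all stereocentres as in 39 | CC[C@@H]1C[C@]23OC(=O)C(C(=O)[C@@]4(C)[C@@H]5C[C@H](O[Si](C)(C)C(C)(C)C)[C@H](C)[C@H](O[Si](C)(C)C(C)(C)C)[C@H]5C=C[C@H]4CC#CC[C@]2(C)C=C1O[Si](C(C)C)(C(C)C)C(C)C)=C3OC | intermediate
35 | enol triflate corresponding to 34 | CC[C@@H]1C[C@]23OC(=O)C(C(=O)[C@@]4(C)[C@@H]5C[C@H](O[Si](C)(C)C(C)(C)C)[C@H](C)[C@H](O[Si](C)(C)C(C)(C)C)[C@H]5C=C[C@H]4CC#CC[C@]2(C)C=C1OS(=O)(=O)C(F)(F)F)=C3OC | intermediate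
36 | as 35 with CH3 in place of OTf | CC[C@@H]1C[C@]23OC(=O)C(C(=O)[C@@]4(C)[C@@H]5C[C@H](O[Si](C)(C)C(C)(C)C)[C@H](C)[C@H](O[Si](C)(C)C(C)(C)C)[C@H]5C=C[C@H]4CC#CC[C@]2(C)C=C1C)=C3OC | intermediate
37 | as 36 with the (Z)-alkene in place of the alkyne | CC[C@@H]1C[C@]23OC(=O)C(C(=O)[C@@]4(C)[C@@H]5C[C@H](O[Si](C)(C)C(C)(C)C)[C@H](C)[C@H](O[Si](C)(C)C(C)(C)C)[C@H]5C=C[C@H]4C/C=C\C[C@]2(C)C=C1C)=C3OC | intermediate
38 | bis(tert-butyldimethylsilyl) ether of 39 | CC[C@@H]1C[C@]23OC(=O)/C(=C(\O)[C@@]4(C)[C@@H]5C[C@H](O[Si](C)(C)C(C)(C)C)[C@H](C)[C@H](O[Si](C)(C)C(C)(C)C)[C@H]5C=C[C@H]4C/C=C\C[C@]2(C)C=C1C)C3=O | intermediate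
39 | CNP0259772.1 | CC[C@@H]1C[C@]23OC(=O)/C(=C(\O)[C@@]4(C)[C@@H]5C[C@H](O)[C@H](C)[C@H](O)[C@H]5C=C[C@H]4C/C=C\C[C@]2(C)C=C1C)C3=O | target

## Step count and risks

Total: 30 steps (13 for the decalin aldehyde, 8 for the spiro tetronate, 9 after the union). Longest linear sequence: 22 steps (steps 1–13, then 22–30).

Steps most likely to fail:

1. Step 25 (proposed new method). The ring closure may lose to oligomerisation, to protodestannylation, to ionisation followed only by proton loss, to capture of the cation by the neighbouring acyl oxygen, or to attack on the wrong face of the cation. Fallback (known chemistry; the same bond is made between the fragments and the ring is closed at the acyl–tetronate bond instead): it sets out from 17 and 28. Aldehyde 17 would be reduced with NaBH4 in MeOH to the neopentyl alcohol F1. The stannylcopper reagent of step 23 would turn F1 into the allenylstannane alcohol F2. F2 and 28 would be joined with Me3SiOTf in CH2Cl2 at −78 °C, the intermolecular Lewis-acid conjugate propargylation of an enone equivalent by an allenylstannane, to give the alkyne-linked silyl enol ether alcohol F3. Dess–Martin oxidation would give the aldehyde F4. LiN(i-Pr)2 in THF at −78 °C under high dilution would lithiate tetronate C3 and close the ring onto the aldehyde to give the macrocyclic carbinol F5. Dess–Martin oxidation of F5 comes back to the route at 34.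

2. Step 19. Cycloaddition at the fully substituted, inside-methyl diene terminus with the bulky acetal dienophile may be too slow, so that desilylation or polymerisation of the diene wins, or the exo and facial preferences may erode. Fallback (the dienophile is changed to the flat 5-methylene tetronate, which forms the spiro tetronate in one step): it sets out from 25 and commercial 4-methoxyfuran-2(5H)-one. The furanone would be hydroxymethylated at C5 (LiN(i-Pr)2, then CH2O) to 5-(hydroxymethyl)-4-methoxyfuran-2(5H)-one F6 and dehydrated (MsCl, Et3N) to 4-methoxy-5-methylenefuran-2(5H)-one F7. Thermal cycloaddition of F7 with 25 (toluene, 130 °C, exo as for this dienophile class) comes back to the route at 28, formed as the racemate. The unwanted enantiomer series would be removed as the separable diastereomer after step 22.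

3. Step 21. The tertiary hydroxyl, flanked by a fully substituted carbon, may not add to the ketenylidene ylide, or the intramolecular Wittig closure onto the ester may stall. Fallback (classical Dieckmann route): it sets out from 27. Acetylation (Ac2O, DMAP, Et3N) would give the acetate F8. LiN(SiMe3)2 in THF/HMPA would cyclise it to the tetronic acid F9. O-Methylation with Me3SiCHN2 in MeOH/toluene comes back to the route at 28.

Further compounds
F1 | step 25 | neopentyl alcohol from reduction of 17 (CH2OH in place of CHO) | OC[C@@]1(C)[C@@H]2C[C@H](O[Si](C)(C)C(C)(C)C)[C@H](C)[C@H](O[Si](C)(C)C(C)(C)C)[C@H]2C=C[C@H]1CC#CCCl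
F2 | step 25 | allenylstannane alcohol (chain CH2–C(SnBu3)=C=CH2) | OC[C@@]1(C)[C@@H]2C[C@H](O[Si](C)(C)C(C)(C)C)[C@H](C)[C@H](O[Si](C)(C)C(C)(C)C)[C@H]2C=C[C@H]1CC(=C=C)[Sn](CCCC)(CCCC)CCCC
F3 | step 25 | alkyne-linked union product of F2 and 28 (quaternary carbon formed, silyl enol ether, free CH2OH, tetronate C3–H) | OC[C@@]1(C)[C@@H]2C[C@H](O[Si](C)(C)C(C)(C)C)[C@H](C)[C@H](O[Si](C)(C)C(C)(C)C)[C@H]2C=C[C@H]1CC#CC[C@]3(C)C=C(O[Si](C(C)C)(C(C)C)C(C)C)[C@H](CC)C[C@]34OC(=O)C=C4OC
F4 | step 25 | aldehyde from oxidation of F3 | O=C[C@@]1(C)[C@@H]2C[C@H](O[Si](C)(C)C(C)(C)C)[C@H](C)[C@H](O[Si](C)(C)C(C)(C)C)[C@H]2C=C[C@H]1CC#CC[C@]3(C)C=C(O[Si](C(C)C)(C(C)C)C(C)C)[C@H](CC)C[C@]34OC(=O)C=C4OC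
F5 | step 25 | macrocyclic carbinol (34 with CH(OH) in place of the acyl C=O; carbinol epimers) | CC[C@@H]1C[C@]23OC(=O)C(C(O)[C@@]4(C)[C@@H]5C[C@H](O[Si](C)(C)C(C)(C)C)[C@H](C)[C@H](O[Si](C)(C)C(C)(C)C)[C@H]5C=C[C@H]4CC#CC[C@]2(C)C=C1O[Si](C(C)C)(C(C)C)C(C)C)=C3OC
F6 | step 19 | 5-(hydroxymethyl)-4-methoxyfuran-2(5H)-one (racemic) | COC1=CC(=O)OC1CO
F7 | step 19 | 4-methoxy-5-methylenefuran-2(5H)-one | COC1=CC(=O)OC1=C
F8 | step 21 | acetate of 27 | CC[C@@H]1C[C@@](OC(C)=O)(C(=O)OC)C(C)(OC)C=C1O[Si](C(C)C)(C(C)C)C(C)C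
F9 | step 21 | tetronic acid (28 with 4-OH in place of 4-OCH3) | CC[C@@H]1C[C@]2(OC(=O)C=C2O)C(C)(OC)C=C1O[Si](C(C)C)(C(C)C)C(C)C
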